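**Assumption:** the SMILES holds no stereocentre and no stereodefined double bond. The target is therefore achiral (one enol tautomer of a fast-exchanging set is drawn) and no enantioselective step is needed.

## Retrosynthetic overview
1. Cut only the aryl C–CH2 bond. This gives 2,6-dihydroxy-4-methoxybutyrophenone as the carbon nucleophile and a 6-methylene trione as the electrophile, so the bridge carbon belongs to the dearomatised half and no formaldehyde is used.
2. The methylene trione comes from oxidation of the C6-methyl group of 2-acetyl-4,4,6-trimethylcyclohexane-1,3,5-trione.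
3. Key step: all three C–CH3 bonds (the gem-dimethyl group and the future bridge carbon) are made in one dearomatising triple C-methylation of 2,4,6-trihydroxyacetophenone.
4. The aromatic half comes from threefold-symmetric 1,3,5-trimethoxybenzene by acylation and chelation-controlled double demethylation in one flask.
5. No ring is built. Both carbocycles are bought as benzene rings: ring A is dearomatised and ring B stays aromatic.

## Route

Step 1
Reactants: 1 1,3,5-trimethoxybenzene; 2 butanoyl chloride
Product: 5 1-(2,6-dihydroxy-4-methoxyphenyl)butan-1-one, via trimethoxy ketone 3 (not isolated), via monophenol ketone 4 (not isolated)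
Conditions: AlCl3 (4.0 equiv), PhCl, 0 °C to rt, 1 h, then 85 °C, 4 h; ice/2 M HCl
Reagents that add atoms: none
Why: Friedel–Crafts acylation happens only once because the ketone deactivates the ring, and AlCl3 held on the carbonyl oxygen then cleaves only the two ortho methyl ethers through six-membered chelates (chloride attack at methyl), leaving the unchelated para OMe in place; no stereocentre is formed.

Step 2
Reactants: 6 1-(2,4,6-trihydroxyphenyl)ethan-1-one (dried commercial monohydrate)
Product: 10 2-acetyl-3,5-dihydroxy-4,4,6-trimethylcyclohexa-2,5-dien-1-one, via monomethyl phenol 7 (not isolated), via aromatic dimethyl ketone 8 (not isolated), via acetylfilicinic acid 9 (not isolated)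
Conditions: NaOMe (4.2 equiv), MeI (3.1 equiv), MeOH, 0 °C to 45 °C (sealed), 16 h; 2 M HCl
Reagents that add atoms: iodomethane (MeI), CI
Why: Alkylative dearomatisation, in which the phloroglucinol polyanion reacts with MeI at its two free ring carbons, both dimethyl intermediates 8 and 9 converge on the same trimethyl product 10, and the more hindered fourth methylation is held back by the MeI stoichiometry; the quaternary carbon carries two identical methyl groups, so no stereocentre is formed.

Step 3
Reactants: 10 2-acetyl-3,5-dihydroxy-4,4,6-trimethylcyclohexa-2,5-dien-1-one; 5 1-(2,6-dihydroxy-4-methoxyphenyl)butan-1-one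
Product: 13 2-acetyl-6-[(3-butanoyl-2,4-dihydroxy-6-methoxyphenyl)methyl]-3,5-dihydroxy-4,4-dimethylcyclohexa-2,5-dien-1-one, via TEMPO adduct 11 (not isolated), via methylene trione 12 (not isolated)
Conditions: TEMPO (1.1 equiv), Ag2O (0.75 equiv), THF, 0 °C, 1 h; filter through Celite under N2; add 5 (2.0 equiv), 45 °C, 12 h
Reagents that add atoms: TEMPO, CC1(C)CCCC(C)(C)N1[O] (its atoms sit only in intermediate 11 and leave again as the hydroxylamine)
Why: Proposed new method: Ag2O oxidises the silver enolate of 10 by one electron and TEMPO caps the C6 radical as the weak tertiary alkoxyamine 11 (racemic, its stereocentre is erased at once), which by reversible homolysis and disproportionation slowly releases the doubly activated Michael acceptor 12; with the oxidant already filtered off, 12 is taken by one of the two equivalent ring C–H carbons of excess 5 in a Friedel–Crafts-type conjugate addition whose rearomatisation and re-enolisation are the irreversible sink, so only the cross-coupled product and a single regioisomer can form and the product has no stereocentre; the closest known reactions are the TEMPO/Ag2O oxidation of 4,4,6-trimethyl acylcyclohexanetriones to such methylene triones for hetero-Diels–Alder trapping, and the Michael addition of acylphloroglucinols to alkylidene syncarpic acids.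

## Compound list
1 | 1,3,5-trimethoxybenzene | COc1cc(OC)cc(OC)c1 | starting material
2 | butanoyl chloride | CCCC(=O)Cl | starting material
3 | 1-(2,4,6-trimethoxyphenyl)butan-1-one | CCCC(=O)c1c(OC)cc(OC)cc1OC | intermediate (not isolated)
4 | 1-(2-hydroxy-4,6-dimethoxyphenyl)butan-1-one | CCCC(=O)c1c(O)cc(OC)cc1OC | intermediate (not isolated)
5 | 1-(2,6-dihydroxy-4-methoxyphenyl)butan-1-one | CCCC(=O)c1c(O)cc(OC)cc1O | intermediate
6 | 1-(2,4,6-trihydroxyphenyl)ethan-1-one | CC(=O)c1c(O)cc(O)cc1O | starting material
7 | 1-(2,4,6-trihydroxy-3-methylphenyl)ethan-1-one | CC(=O)c1c(O)cc(O)c(C)c1O | intermediate (not isolated)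
8 | 1-(2,4,6-trihydroxy-3,5-dimethylphenyl)ethan-1-one | CC(=O)c1c(O)c(C)c(O)c(C)c1O | intermediate (not isolated)
9 | 2-acetyl-3,5-dihydroxy-4,4-dimethylcyclohexa-2,5-dien-1-one (acetylfilicinic acid) | CC(=O)C1=C(O)C(C)(C)C(O)=CC1=O | intermediate (not isolated)
10 | 2-acetyl-3,5-dihydroxy-4,4,6-trimethylcyclohexa-2,5-dien-1-one | CC(=O)C1=C(O)C(C)(C)C(O)=C(C)C1=O | intermediate
11 | 2-acetyl-3-hydroxy-4,4,6-trimethyl-6-[(2,2,6,6-tetramethylpiperidin-1-yl)oxy]cyclohex-2-ene-1,5-dione (racemic) | CC(=O)C1=C(O)C(C)(C)C(=O)C(C)(ON2C(C)(C)CCCC2(C)C)C1=O | intermediate (not isolated)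
12 | 2-acetyl-3-hydroxy-4,4-dimethyl-6-methylidenecyclohex-2-ene-1,5-dione | CC(=O)C1=C(O)C(C)(C)C(=O)C(=C)C1=O | intermediate (not isolated)
13 | 2-acetyl-6-[(3-butanoyl-2,4-dihydroxy-6-methoxyphenyl)methyl]-3,5-dihydroxy-4,4-dimethylcyclohexa-2,5-dien-1-one (achiral) | CCCC(=O)c1c(O)cc(OC)c(CC2=C(O)C(C)(C)C(O)=C(C(C)=O)C2=O)c1O | target

**Total step count:** 3. **Longest linear sequence:** 2 (step 1 or step 2, then step 3).

## Steps most likely to fail

**Step 3 (highest risk).**
- Failure modes: 12 may dimerise, may be reduced back to 10 by the hydroxylamine, or may alkylate 5 twice.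
- Fallback: exchange the roles of the two halves and take the bridge carbon from formaldehyde. It sets out from 5.
- Aqueous HCHO and Me2NH (1 equiv each, EtOH, rt) convert 5 into the Mannich base 1-[3-(dimethylaminomethyl)-2,6-dihydroxy-4-methoxyphenyl]butan-1-one F1.
- In parallel, the methylation of 6 is stopped at two equivalents of MeI and acetylfilicinic acid 9 is isolated.
- Heating F1 with 9 (1.2 equiv) in dioxane at 100 °C expels Me2NH. The aromatic ortho-quinone methide is then captured by the free ring C–H carbon of 9.
- The fallback comes back to the route at 13.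

**Step 2.**
- Failure modes: over-methylation to the tetramethyl trione, or O-methylation.
- Fallback: install the first two methyl groups reductively while the ring is still aromatic, so that dearomatisation needs only one C–C bond. It sets out from 6.
- A double Mannich reaction (HCHO and Me2NH, 2.2 equiv each, EtOH) gives 1-[3,5-bis(dimethylaminomethyl)-2,4,6-trihydroxyphenyl]ethan-1-one F2.
- Hydrogenolysis (H2, Pd/C, MeOH/AcOH, 60 °C) gives 8, which is isolated this time.
- One methylation at either of its two equivalent methyl-bearing carbons (NaOMe 2.2 equiv, MeI 1.05 equiv, MeOH) brings the fallback back to the route at 10.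

**Step 1.**
- Failure modes: the second demethylation stays incomplete, the para ether is lost, or the ring is deacylated at 85 °C.
- Fallback: set the oxygen pattern by selective methylation instead of selective demethylation. It sets out from 2.
- Friedel–Crafts acylation of benzene-1,3,5-triol F3 with 2 (AlCl3, CH2Cl2/PhNO2, 40 °C) gives 1-(2,4,6-trihydroxyphenyl)butan-1-one F4.
- The 4-OH of F4 is the most acidic hydroxyl and the only one not hydrogen-bonded to the ketone. It is methylated with Me2SO4 (1.0 equiv) and K2CO3 (1.0 equiv) in acetone.
- The fallback comes back to the route at 5.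

## Further compounds
F1 | step 3 | 1-[3-(dimethylaminomethyl)-2,6-dihydroxy-4-methoxyphenyl]butan-1-one | CCCC(=O)c1c(O)cc(OC)c(CN(C)C)c1O
F2 | step 2 | 1-[3,5-bis(dimethylaminomethyl)-2,4,6-trihydroxyphenyl]ethan-1-one | CC(=O)c1c(O)c(CN(C)C)c(O)c(CN(C)C)c1O
F3 | step 1 | benzene-1,3,5-triol (phloroglucinol) | Oc1cc(O)cc(O)c1
F4 | step 1 | 1-(2,4,6-trihydroxyphenyl)butan-1-one | CCCC(=O)c1c(O)cc(O)cc1O
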